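## Structural features

The target is a C15 tetracycle with acetates on C12, C3 and C11 and a free hydroxyl on C4. Ring A (C1–C2–C3–C4–C5–C6) is fused along C1–C6 to a tricyclo[2.2.1.0]heptane cage: C6 is the apex, C1, C7 and C11 are the three one-carbon bridges, and C8–C9–C10 is the cyclopropane (C10 carries the methyl group, C12 is the CH2O group on C1). Four carbons are fully substituted (C1, C5, C6, C10) and C5–C6–C1 are contiguous. Of the eight stereocentres, C8, C9 and C10 follow from the cage topology once C1 and C6 are fixed. Across C1–C6 the arm C12 is anti to C11 and C2 lies on the C11 flank. The C3 and C4 oxygens are cis to each other and to C12, on the ring-A face flanked by the axial C12 arm and an axial C5 methyl group. The C11 acetate points to the C7 flank, away from ring A. Fragile points are the cyclopropylcarbinyl C11–O bond (ionisation, homoallyl opening), cyclopropyl ketone intermediates (electron transfer, strong acid), and the vicinal C3 acetate/C4 alcohol (acyl migration). The real difficulty is threefold: the C5–C6 bond between two fully substituted carbons next to quaternary C1, the relative configuration C1/C6, and oxygen on the hindered face at C3/C4. The key step uses the fact that the C5–C6 bond has oxygenated C11 on C6 and the C3/C4 oxygenation beside C5: a C3=C4 alkene plus a C11 ketone is the retron of a [3,3] shift of C6=C11–O–C3–C4=C5 held in a cyclopenta-fused dihydropyran.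

## Logic of the disconnections

**33 back to 31.** The C3–O and C4–O bonds are cut together, leaving the C3=C4 alkene. A cis-hydroxy acetate on the C12 face, with the acyl group on the axial oxygen, is what an iodonium/acetoxonium sequence delivers. Two stereocentres and the ester/alcohol differentiation are removed in one operation. The forward step must put the large electrophile on the open face and the oxygen nucleophile on the hindered one, and the other two acetates must already be present because free hydroxyls would capture the iodonium ion.

**31 back to 27, through 29 and 28.** The C11–O bond and the acyl bonds at C12 and C11 are cut; C11 becomes a ketone and C12–O a pivalate. Hydride can reach C11 only from the C7 flank, which gives the wrong epimer; an oxygen nucleophile attacking a C11 cation from that same open flank gives the right one. The C11 stereocentre is removed and one hydride step also frees C12. The forward ionisation at a cyclopropylcarbinyl centre must be trapped at C11 before the cage opens.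

**27 back to 25.** C9–C8 and C9–C10 are cut, which opens the cyclopropane and two cage rings and leaves a C8=C10 enone with a sulfonylmethyl arm on C1. C9 is bonded to both the β- and the α-carbon of a latent enone, the footprint of a Michael-initiated ring closure by a nucleophile that carries its own leaving group. Three rings and the stereocentres C8, C9 and C10 disappear. The forward step needs the C9 arm anti to C5 across C1–C6, which means the C1/C6 relative configuration must be right.

**25 back to 23.** The C8=C10 unsaturation is removed. The saturated ketone is the direct product of the key step, and only C10 is enolisable, so the dehydrogenation is regiochemically unambiguous and C10 never has to be controlled. The forward step must leave the sulfone and the pivalate alone.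

**23 back to 22 (key).** C5–C6 is cut and O–C3 is re-formed. Ring A, the bond between two fully substituted carbons and the C6 stereocentre are exchanged for an enol ether that comes from a cyclodehydration. The forward step needs the C3 alkenyl group cis to the C12 arm and a concerted, not dissociative, pathway.

**22 back to 18, through 20 and 19.** The enol ether C11–O bond and the pivalate C–O bond are cut, and the C12 and C3 oxygens are gathered into a γ-lactone whose carbonyl carbon is C12. In the lactone the C3 oxygen is masked while C9 is worked on, and C1/C3 sit in a five-membered ring where their relationship can be set reliably. After lactone reduction the primary hydroxyl must be capped before the ketone is unmasked, otherwise it competes with the C3 hydroxyl for C11. A pivalate is used, not a benzyl ether: hydrogenolysis would endanger the alkene and the cyclopropane later, whereas the pivalate falls in the hydride step.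

**18 back to 11.** The C9–S bond is cut, C9 returns to the carboxyl level, and the C11 ketal is removed. C1 can only be assembled as a doubly stabilised carbanion, so C9 must arrive as an ester carbon. The forward sequence needs the C9 ester to be distinguishable from the lactone, hence an allyl ester. A β-keto sulfone is avoided as a building block because its acidic methylene would quench any enolate partner.

**11 back to 7 and 10.** C1–C6 is cut. The 1,4-dicarbonyl relationship points to a stabilised carbanion and an α-chloro ketone. The butyrolactone enolate is attacked trans to its C3 substituent; this is what fixes C1, and C6 trans to the alkenyl group on the lactone becomes alkenyl cis to C12 in 22. The quaternary centre and its configuration are reduced to the single stereocentre C3. The forward step is an SN2 reaction of a tertiary carbanion at a secondary carbon.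

**7 back to 5, then to 3 and 4.** The lactone C–O bond and the C3–H bond are cut (C3 ketone), then C1–C2. C3 is an allylic carbinol, so all absolute stereochemistry comes from one catalytic enone reduction. The catalyst must tell the alkenyl group from the CH2 group.

**3 back to 1, and 10 back to 8.** The C–Br and C–Cl bonds are cut. Kinetic silyl enol ethers define the halogenation site in both commercial ketones.

## Other disconnections considered

**Alternative 1:** The cut is the ring-A bond C1–C2, made on a finished cage. In the forward sense the bromoacetal A2 (C11 oxygen carrying CH(OEt)CH2Br, C1 an exocyclic alkenylboronate carbon) would be treated with Bu3SnH. The C2 radical adds to C1 in a 6-exo Ueno–Stork cyclisation, the α-boryl radical is reduced, and the cage-fused ethoxytetrahydropyran A1 results.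
- In its favour: the oxygen tether delivers C2 to C1 from the C11 flank through a cyclic transition state on a rigid framework; radicals tolerate the congestion; the boronate is a masked C12 hydroxyl and the acetal carbon a masked C3.
- Against it: the tether can only start from a C11 oxygen that points toward C1, which is the C11 epimer of the target (A1 shows exactly this), so the C11 inversion remains. The whole cage, including C5–C6 and the cyclopropane, must exist before the key step, so the hardest bonds are moved upstream, not solved. Ring A is still open afterwards (acetal unmasking, methylenation, ring-closing metathesis between C3 and C4, for example with the second-generation Grubbs catalyst), and the C3/C4 oxygenation meets the same facial problem.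
- Comparison: for the C1 stereocentre the tethered radical addition is at least the equal of the lactone alkylation of step 5, probably the better. In step economy it is poorer, because a temporary ring is made and dismantled. Structurally it does not address C5–C6, which the [3,3] shift does.

**Alternative 2:** The cut is C1–C6 and C9–C10 at once. In the forward sense, heating A4 (a 5,5-dimethoxycyclopentadiene substituted at both diene termini, with a tethered nitroacrylate C1=C9) would give A3; ring A and the bicyclo[2.2.1]heptene close together.
- In its favour: two C–C bonds, two rings and three fully substituted carbons (C1, C6, C10) in one step. The ketal blocks hydrogen shifts in the diene and becomes the C11 oxygen. The C3/C4 diol is carried as an acetonide from the start, which removes the late face-selective oxidation; on this point it is better than the chosen plan. The nitro group activates the dienophile and could later serve to close C8–C9.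
- Against it: a diene substituted at both termini and a trisubstituted dienophile must join C1 to C6 next to quaternary C5, a very crowded transition state, and such dienes tend to dimerise. Facial selectivity relative to the acetonide-bearing tether and the endo/exo sense are not obviously controlled. After the step the C7=C8 alkene must still become the C8–C9 cyclopropane bond and a C7 methylene, the ester must be reduced, and C11 must be reduced with the same facial issue.
- Comparison: a cycloaddition gives more bonds per step than the sigmatropic shift, so it is equal or better on convergence. The chosen key step has an unambiguous stereochemical relay (C3 to C6) and a precursor made by cyclodehydration. The overall count would probably not be lower once A4 and the post-cycloaddition adjustments are included.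

**Alternative 3:** The cut is C1–C6 and C9–C11, with C9–C11 later traded for C9–C10. In the forward sense, irradiation of A6 (a 2-silyloxycyclopent-2-enone with the C10 carbonyl and a tethered silyl enol ether C1=C9) would give the cyclobutane A5 with ring A closed. Addition at C10 and a pinacol-type migration of C9 from C11 to C10 would then relieve the four-membered ring and give the bicyclo[2.2.1] skeleton with C11 as ketone.
- In its favour: intramolecular enone–alkene photocycloadditions form congested bonds, vicinal quaternary centres included, under mild conditions. The four-atom tether should give ring A with straight regiochemistry. The diol is present as an acetonide and the C12 ether is in place, again better than the chosen plan for the late oxidation.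
- Against it: it needs photochemical equipment and a chromophore whose excited-state behaviour is less predictable. Facial selectivity relative to the acetonide is open. The migration has a choice of bonds (C9 or C6) and needs a specific alignment. The cyclopropane bond C8–C9 is still missing afterwards.
- Comparison: two bonds and two rings in the key step against one bond and one ring in the chosen plan, so better in bond count. The cage is not finished, however, and more steps follow, whereas the chosen plan closes the three remaining rings in one base-induced operation and uses only ground-state chemistry.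

Key step: step 14

Assumption (remark on the chemistry): C6 and C10 of the cyclopentanone unit are epimerisable and later become sp2 (C6 in step 13, C10 in step 15), so they are carried as epimer mixtures and left undefined in the SMILES until then.

## Route

Step 1
Reactants: 1 mesityl oxide (4-methylpent-3-en-2-one)
Product: 3 1-bromo-4-methylpent-3-en-2-one, via silyl dienol ether 2 (not isolated)
Conditions: LiN(iPr)2, THF, −78 °C; Me3SiCl; then NBS, THF, −78 to 0 °C
Reagents that add atoms: N-bromosuccinimide, O=C1CCC(=O)N1Br; chlorotrimethylsilane, C[Si](C)(C)Cl (silicon stays only in 2)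
Why: Kinetic deprotonation at the methyl group and O-silylation give the cross-conjugated silyl dienol ether, whose terminal CH2 is brominated by NBS (α-halogenation of a silyl enol ether); no stereocentre is formed.

Step 2
Reactants: 3 1-bromo-4-methylpent-3-en-2-one; 4 diallyl malonate
Product: 5 diallyl 2-(4-methyl-2-oxopent-3-en-1-yl)malonate
Conditions: NaH, excess 4, THF, 0 °C to rt
Reagents that add atoms: none
Why: Malonate alkylation (SN2) by a primary α-bromo ketone forms C1–C2; excess malonate suppresses double alkylation and the β,β-disubstituted enone resists conjugate addition.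

Step 3
Reactants: 5 diallyl 2-(4-methyl-2-oxopent-3-en-1-yl)malonate
Product: 7 allyl (5R)-5-(2-methylprop-1-en-1-yl)-2-oxooxolane-3-carboxylate, via hydroxy diester 6 (not isolated)
Conditions: (S)-2-methyl-CBS-oxazaborolidine (cat.), catecholborane, toluene, −78 °C; aqueous work-up; K2CO3 (cat.), THF, rt
Reagents that add atoms: none
Why: Corey–Bakshi–Shibata reduction with the alkenyl group as the large substituent should give the (R)-carbinol at C3 with the (S)-catalyst, and catecholborane at low temperature leaves the allyl esters alone. The hydroxyl then closes the γ-lactone by 5-exo transesterification; the carbon between the two carbonyls stays epimerisable and is fixed in step 5.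

Step 4
Reactants: 8 2-methylcyclopentanone
Product: 10 2-chloro-5-methylcyclopentanone, via silyl enol ether 9 (not isolated)
Conditions: LiN(iPr)2, THF, −78 °C; Me3SiCl; then NCS, THF, 0 °C
Reagents that add atoms: N-chlorosuccinimide, O=C1CCC(=O)N1Cl; chlorotrimethylsilane, C[Si](C)(C)Cl (silicon stays only in 9)
Why: Kinetic enolisation on the unsubstituted side (C6) and silylation define the site of chlorination by NCS; the racemic diastereomer mixture is acceptable because C6 and C10 are erased later.

Step 5
Reactants: 7 allyl (5R)-5-(2-methylprop-1-en-1-yl)-2-oxooxolane-3-carboxylate; 10 2-chloro-5-methylcyclopentanone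
Product: 11 allyl (3R,5R)-3-(3-methyl-2-oxocyclopentyl)-5-(2-methylprop-1-en-1-yl)-2-oxooxolane-3-carboxylate
Conditions: K2CO3, DMF, rt to 50 °C
Reagents that add atoms: none
Why: Malonate-type SN2 alkylation of the lactone–ester carbanion by the α-chloro ketone forms C1–C6. The electrophile should enter the butyrolactone enolate trans to the C3 alkenyl group (1,3-induction), which sets quaternary C1 with C6 trans and the ester carbon C9 cis to the alkenyl group.

Step 6
Reactants: 11 allyl (3R,5R)-3-(3-methyl-2-oxocyclopentyl)-5-(2-methylprop-1-en-1-yl)-2-oxooxolane-3-carboxylate
Product: 12 ethylene ketal of 11 at C11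
Conditions: Me3SiOCH2CH2OSiMe3, Me3SiOTf (cat.), CH2Cl2, −78 to −20 °C
Reagents that add atoms: 1,2-bis(trimethylsilyloxy)ethane, C[Si](C)(C)OCCO[Si](C)(C)C
Why: Silyl-transfer ketalisation under aprotic, cold conditions protects the C11 ketone for the hydride steps without ionising the allylic lactone C3–O bond.

Step 7
Reactants: 12 ethylene ketal of 11 at C11
Product: 13 lactone carboxylic acid (C9 as CO2H)
Conditions: Pd(PPh3)4 (cat.), HCO2H, Et3N, THF, rt
Reagents that add atoms: none
Why: Zerovalent palladium ionises the allyl ester and formate reduces the allyl fragment (Tsuji–Trost type deallylation). The lactone is untouched and a malonic half acid with a quaternary carbon should not decarboxylate at room temperature.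

Step 8
Reactants: 13 lactone carboxylic acid (C9 as CO2H)
Product: 15 hydroxymethyl lactone (C9 as CH2OH), via acid chloride 14 (not isolated)
Conditions: 1-chloro-N,N,2-trimethylprop-1-en-1-amine, CH2Cl2, 0 °C; then NaBH4, THF, −30 to 0 °C
Reagents that add atoms: 1-chloro-N,N,2-trimethylprop-1-en-1-amine, CC(C)=C(Cl)N(C)C (chlorine stays only in 14)
Why: The neutral chloroenamine converts the hindered acid into its chloride, which NaBH4 reduces to the primary alcohol much faster than it attacks the lactone; the ketal shields C11.

Step 9
Reactants: 15 hydroxymethyl lactone (C9 as CH2OH)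
Product: 16 phenylthiomethyl lactone
Conditions: PhSSPh, PBu3, pyridine, 60 °C
Reagents that add atoms: diphenyl disulfide, c1ccccc1SSc1ccccc1
Why: Phosphine–disulfide thioetherification: thiophenolate displaces the alkoxyphosphonium group at the primary carbon C9. The C3 oxygen is locked in the lactone, so no cyclic ether can form.

Step 10
Reactants: 16 phenylthiomethyl lactone
Product: 18 phenylsulfonylmethyl lactone, via sulfoxide 17 (not isolated)
Conditions: (NH4)6Mo7O24·4H2O (cat.), 30% H2O2, EtOH, 0 °C to rt
Reagents that add atoms: hydrogen peroxide, OO
Why: Molybdate-catalysed peroxide oxidation takes the sulfide through the sulfoxide to the sulfone and is expected to spare the trisubstituted alkene.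

Step 11
Reactants: 18 phenylsulfonylmethyl lactone
Product: 19 (2S,4R)-2-(benzenesulfonylmethyl)-6-methyl-2-(9-methyl-1,4-dioxaspiro[4.4]nonan-6-yl)hept-5-ene-1,4-diol
Conditions: LiBH4, THF, 0 °C to rt
Reagents that add atoms: none
Why: Hydride reduction of the lactone frees the C12 primary and C3 secondary allylic hydroxyls; sulfone and ketal are inert.

Step 12
Reactants: 19 (2S,4R)-2-(benzenesulfonylmethyl)-6-methyl-2-(9-methyl-1,4-dioxaspiro[4.4]nonan-6-yl)hept-5-ene-1,4-diol
Product: 20 C12 pivalate of 19 with free C3 hydroxyl
Conditions: PivCl, pyridine, CH2Cl2, 0 °C
Reagents that add atoms: pivaloyl chloride, CC(C)(C)C(=O)Cl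
Why: The bulky acyl chloride should acylate the primary hydroxyl in preference to the secondary one. The pivalate has no α-hydrogen, survives the later base steps and is removed by the hydride of step 17.

Step 13
Reactants: 20 C12 pivalate of 19 with free C3 hydroxyl
Product: 22 [(2R,4S)-4-(benzenesulfonylmethyl)-7-methyl-2-(2-methylprop-1-en-1-yl)-2,3,4,5,6,7-hexahydrocyclopenta[b]pyran-4-yl]methyl 2,2-dimethylpropanoate, via mixed hydroxyethyl ketal 21 (not isolated)
Conditions: PPTS (cat.), toluene, 5 Å MS, 90 °C
Reagents that add atoms: none
Why: Acid-catalysed transketalisation: the C3 hydroxyl captures the oxocarbenium ion of the opened dioxolane (six-membered ring), and loss of ethylene glycol under equilibrating conditions should give the ring-fusion enol ether C11=C6. The acid is kept weak to spare the allylic C3–O bond; C1 and C3 are untouched, so the alkenyl group is cis to the C12 arm.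

Step 14
Reactants: 22 [(2R,4S)-4-(benzenesulfonylmethyl)-7-methyl-2-(2-methylprop-1-en-1-yl)-2,3,4,5,6,7-hexahydrocyclopenta[b]pyran-4-yl]methyl 2,2-dimethylpropanoate
Product: 23 [(5R,10S)-10-(benzenesulfonylmethyl)-2,6,6-trimethyl-1-oxospiro[4.5]dec-7-en-10-yl]methyl 2,2-dimethylpropanoate
Conditions: toluene (degassed), iPr2NEt (trace), sealed tube, 180 °C
Reagents that add atoms: none
Why: The allyl vinyl ether C6=C11–O–C3–C4=C5 undergoes a concerted [3,3] sigmatropic shift through a boat-like six-membered transition state enforced by the dihydropyran ring: C5–C6 forms as O–C3 breaks and C11 becomes the ketone. The closest known reaction type is the thermal Claisen rearrangement of 2-alkenyl-3,4-dihydro-2H-pyrans to 4-acylcyclohexenes. Ring A (C1–C2–C3=C4–C5–C6) closes by this suprafacial ring exchange as the heterocycle opens, so the ring is formed in a pericyclic and not an ionic mode. The only new stereocentre, C6, is controlled by C3: the alkenyl group lies over the enol ether face that is cis to C12, C5 bonds to that face, and C9 ends anti to C5 across C1–C6, which is the arrangement the cage needs. The step needs the concerted pathway to win over heterolysis of the allylic C3–O bond; a non-polar medium, an amine trace and the absence of acid are meant to secure this. Regiochemistry is secured because bonding of C3 to C6 would give a cyclobutane. Carbonyl formation should pay for joining the fully substituted C5 and C6 and for the syn-axial contact between the alkenyl group and the C12 arm in the transition state. C10 stays an epimer mixture and is erased in step 15.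

Step 15
Reactants: 23 [(5R,10S)-10-(benzenesulfonylmethyl)-2,6,6-trimethyl-1-oxospiro[4.5]dec-7-en-10-yl]methyl 2,2-dimethylpropanoate
Product: 25 [(5R,10S)-10-(benzenesulfonylmethyl)-2,6,6-trimethyl-1-oxospiro[4.5]deca-2,7-dien-10-yl]methyl 2,2-dimethylpropanoate, via silyl enol ether 24 (not isolated)
Conditions: Me3SiOTf, Et3N, CH2Cl2, 0 °C; then Pd(OAc)2, MeCN, rt
Reagents that add atoms: trimethylsilyl trifluoromethanesulfonate, C[Si](C)(C)OS(=O)(=O)C(F)(F)F (silicon stays only in 24)
Why: Saegusa–Ito oxidation: C10 is the only enolisable position, so one silyl enol ether forms without strong base. Divalent palladium then gives the C8=C10 enone by β-hydride elimination and leaves as zerovalent palladium; the C10 stereocentre is erased.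

Step 16
Reactants: 25 [(5R,10S)-10-(benzenesulfonylmethyl)-2,6,6-trimethyl-1-oxospiro[4.5]deca-2,7-dien-10-yl]methyl 2,2-dimethylpropanoate
Product: 27 cage ketone (C11 ketone; ring-A C3=C4 alkene; C12 pivalate), via bicyclic sulfonyl enolate 26 (not isolated)
Conditions: KOtBu, THF/tBuOH, 0 °C to rt
Reagents that add atoms: none
Why: Michael-initiated ring closure: the sulfonyl carbanion at C9 adds 5-exo-trig to C8 and gives a bicyclo[2.2.1]heptanone enolate, whose carbon C10 then displaces sulfinate at C9 (3-exo-tet). The closest known types are sulfone-based cyclopropanation of Michael acceptors and Michael–Michael–ring-closure routes to tricyclo[2.2.1.0]heptanones. C8, C9 and C10 can only form in the configuration dictated by C1 and C6.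

Step 17
Reactants: 27 cage ketone (C11 ketone; ring-A C3=C4 alkene; C12 pivalate)
Product: 28 cage diol (C12 primary alcohol; C11 alcohol epimeric to the target)
Conditions: LiAlH4, THF, 0 °C
Reagents that add atoms: none
Why: Hydride should attack the cyclopropyl ketone from the C7 flank, because the C1 flank is covered by the ring-A methylene C2; this places the hydroxyl toward ring A (the C11 epimer). The same reagent cleaves the pivalate.

Step 18
Reactants: 28 cage diol (C12 primary alcohol; C11 alcohol epimeric to the target)
Product: 29 C12 monoacetate of 28
Conditions: Ac2O (1 equiv), pyridine, CH2Cl2, 0 °C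
Reagents that add atoms: acetic anhydride, CC(=O)OC(C)=O
Why: The primary hydroxyl acetylates, while the C11 hydroxyl buried under ring A should not react under these conditions.

Step 19
Reactants: 29 C12 monoacetate of 28
Product: 31 cage diacetate (C12 and C11 acetates with the target configuration at C11; ring-A alkene), via mesylate 30 (not isolated)
Conditions: (MeSO2)2O, Et3N, CH2Cl2, −20 °C; then KOAc, AcOH, 60 °C
Reagents that add atoms: potassium acetate, CC(=O)[O-].[K+]; methanesulfonic anhydride, CS(=O)(=O)OS(C)(=O)=O (stays only in 30)
Why: Buffered acetolysis: the compressed sulfonate ionises to the cyclopropylcarbinyl (nortricyclyl) cation, and acetate can add to C11 only from the open C7 flank. This is net inversion to the target configuration.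

Step 20
Reactants: 31 cage diacetate (C12 and C11 acetates with the target configuration at C11; ring-A alkene)
Product: 33 target triacetate CNP0197219.1, via trans iodo acetate 32 (not isolated)
Conditions: I2, AgOAc, AcOH, H2O (1 equiv), rt to 50 °C
Reagents that add atoms: silver acetate, CC(=O)[O-].[Ag+]; water, O; iodine, II (iodine stays only in 32)
Why: Woodward cis-hydroxylation: the iodonium ion should form on the less hindered face (that of C11) and acetate opens it trans-diaxially at C3 from the C12 face. The C3 acetate then displaces silver-activated iodide at C4 to give a cis acetoxonium ion on the C12 face. Water opens this ion to the axial ester (C3) and the equatorial alcohol (C4), so both new stereocentres are cis to C12 and the acetate sits on C3.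

## Compound list

1 | mesityl oxide (4-methylpent-3-en-2-one) | CC(=O)C=C(C)C | starting material
2 | 4-methyl-2-(trimethylsilyloxy)penta-1,3-diene | C=C(O[Si](C)(C)C)C=C(C)C | intermediate (not isolated)
3 | 1-bromo-4-methylpent-3-en-2-one | BrCC(=O)C=C(C)C | intermediate
4 | diallyl malonate | C=CCOC(=O)CC(=O)OCC=C | starting material
5 | diallyl 2-(4-methyl-2-oxopent-3-en-1-yl)malonate | C=CCOC(=O)C(CC(=O)C=C(C)C)C(=O)OCC=C | intermediate
6 | diallyl 2-[(2R)-2-hydroxy-4-methylpent-3-en-1-yl]malonate | C=CCOC(=O)C(C[C@@H](O)C=C(C)C)C(=O)OCC=C | intermediate (not isolated)
7 | allyl (5R)-5-(2-methylprop-1-en-1-yl)-2-oxooxolane-3-carboxylate (both epimers at the ester-bearing carbon) | C=CCOC(=O)C1C[C@H](C=C(C)C)OC1=O | intermediate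
8 | 2-methylcyclopentanone (racemic) | CC1CCCC1=O | starting material
9 | trimethyl[(5-methylcyclopent-1-en-1-yl)oxy]silane | CC1CCC=C1O[Si](C)(C)C | intermediate (not isolated)
10 | 2-chloro-5-methylcyclopentanone (racemic, both diastereomers) | CC1CCC(Cl)C1=O | intermediate
11 | allyl (3R,5R)-3-(3-methyl-2-oxocyclopentyl)-5-(2-methylprop-1-en-1-yl)-2-oxooxolane-3-carboxylate (cyclopentyl group trans to the alkenyl group; C6 and C10 epimers) | C=CCOC(=O)[C@]1(C2CCC(C)C2=O)C[C@H](C=C(C)C)OC1=O | intermediate
12 | allyl (3R,5R)-3-(9-methyl-1,4-dioxaspiro[4.4]nonan-6-yl)-5-(2-methylprop-1-en-1-yl)-2-oxooxolane-3-carboxylate (ethylene ketal of 11) | C=CCOC(=O)[C@]1(C2CCC(C)C23OCCO3)C[C@H](C=C(C)C)OC1=O | intermediate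
13 | (3R,5R)-3-(9-methyl-1,4-dioxaspiro[4.4]nonan-6-yl)-5-(2-methylprop-1-en-1-yl)-2-oxooxolane-3-carboxylic acid | OC(=O)[C@]1(C2CCC(C)C23OCCO3)C[C@H](C=C(C)C)OC1=O | intermediate
14 | acid chloride of 13 (same spatial arrangement at C1 and C3) | ClC(=O)[C@]1(C2CCC(C)C23OCCO3)C[C@H](C=C(C)C)OC1=O | intermediate (not isolated)
15 | (3R,5R)-3-(hydroxymethyl)-3-(9-methyl-1,4-dioxaspiro[4.4]nonan-6-yl)-5-(2-methylprop-1-en-1-yl)oxolan-2-one | OC[C@]1(C2CCC(C)C23OCCO3)C[C@H](C=C(C)C)OC1=O | intermediate
16 | phenylthiomethyl lactone: 15 with CH2SPh in place of CH2OH (same spatial arrangement) | c1ccccc1SC[C@]1(C2CCC(C)C23OCCO3)C[C@H](C=C(C)C)OC1=O | intermediate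
17 | sulfoxide of 16 (both sulfur epimers) | O=S(c1ccccc1)C[C@]1(C2CCC(C)C23OCCO3)C[C@H](C=C(C)C)OC1=O | intermediate (not isolated)
18 | phenylsulfonylmethyl lactone: 15 with CH2SO2Ph in place of CH2OH (same spatial arrangement) | O=S(=O)(c1ccccc1)C[C@]1(C2CCC(C)C23OCCO3)C[C@H](C=C(C)C)OC1=O | intermediate
19 | (2S,4R)-2-(benzenesulfonylmethyl)-6-methyl-2-(9-methyl-1,4-dioxaspiro[4.4]nonan-6-yl)hept-5-ene-1,4-diol | O=S(=O)(c1ccccc1)C[C@](CO)(C1CCC(C)C12OCCO2)C[C@H](C=C(C)C)O | intermediate
20 | [(2S,4R)-2-(benzenesulfonylmethyl)-4-hydroxy-6-methyl-2-(9-methyl-1,4-dioxaspiro[4.4]nonan-6-yl)hept-5-en-1-yl] 2,2-dimethylpropanoate | O=S(=O)(c1ccccc1)C[C@](COC(=O)C(C)(C)C)(C1CCC(C)C12OCCO2)C[C@H](C=C(C)C)O | intermediate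
21 | mixed ketal: cyclopenta-fused tetrahydropyran with a 2-hydroxyethoxy group on C11 | O=S(=O)(c1ccccc1)C[C@@]1(COC(=O)C(C)(C)C)C[C@H](C=C(C)C)OC2(OCCO)C1CCC2C | intermediate (not isolated)
22 | [(2R,4S)-4-(benzenesulfonylmethyl)-7-methyl-2-(2-methylprop-1-en-1-yl)-2,3,4,5,6,7-hexahydrocyclopenta[b]pyran-4-yl]methyl 2,2-dimethylpropanoate (alkenyl cis to CH2OPiv; C10 epimers) | CC(C)(C)C(=O)OC[C@]1(CS(=O)(=O)c2ccccc2)C[C@H](C=C(C)C)OC2=C1CCC2C | intermediate (key-step precursor)
23 | [(5R,10S)-10-(benzenesulfonylmethyl)-2,6,6-trimethyl-1-oxospiro[4.5]dec-7-en-10-yl]methyl 2,2-dimethylpropanoate (C10 epimers) | CC(C)(C)C(=O)OC[C@]1(CS(=O)(=O)c2ccccc2)CC=CC(C)(C)[C@]12CCC(C)C2=O | intermediate (key-step product)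
24 | trimethylsilyl enol ether of 23 (C10=C11) | CC(C)(C)C(=O)OC[C@]1(CS(=O)(=O)c2ccccc2)CC=CC(C)(C)[C@]12CCC(C)=C2O[Si](C)(C)C | intermediate (not isolated)
25 | [(5R,10S)-10-(benzenesulfonylmethyl)-2,6,6-trimethyl-1-oxospiro[4.5]deca-2,7-dien-10-yl]methyl 2,2-dimethylpropanoate | CC(C)(C)C(=O)OC[C@]1(CS(=O)(=O)c2ccccc2)CC=CC(C)(C)[C@]12CC=C(C)C2=O | intermediate
26 | potassium enolate of the bicyclo[2.2.1]heptanone Michael adduct (C9–C8 formed; C9 carries SO2Ph) | CC(C)(C)C(=O)OC[C@]12CC=CC(C)(C)[C@]13C[C@@H](C(C)=C3[O-])[C@@H]2S(=O)(=O)c1ccccc1.[K+] | intermediate (not isolated)
27 | cage ketone: complete tetracycle with C11 ketone, ring-A C3=C4 alkene, C12 pivalate | CC(C)(C)C(=O)OC[C@]12CC=CC(C)(C)[C@]13C[C@@H]1[C@H]2[C@]1(C)C3=O | intermediate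
28 | cage diol: C12 primary alcohol, C11 alcohol with hydroxyl toward ring A (C11 epimer of the target) | OC[C@]12CC=CC(C)(C)[C@]13C[C@@H]1[C@H]2[C@]1(C)[C@@H]3O | intermediate
29 | C12 monoacetate of 28 | CC(=O)OC[C@]12CC=CC(C)(C)[C@]13C[C@@H]1[C@H]2[C@]1(C)[C@@H]3O | intermediate
30 | C11 methanesulfonate of 29 | CC(=O)OC[C@]12CC=CC(C)(C)[C@]13C[C@@H]1[C@H]2[C@]1(C)[C@@H]3OS(C)(=O)=O | intermediate (not isolated)
31 | cage diacetate: C12 and C11 acetates, C11 as in the target (acetate toward C7), ring-A alkene | CC(=O)OC[C@]12CC=CC(C)(C)[C@]13C[C@@H]1[C@H]2[C@]1(C)[C@H]3OC(C)=O | intermediate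
32 | trans iodo acetate: C3 acetate on the C12 face, C4 iodide on the opposite face | CC(=O)OC[C@]12C[C@H](OC(C)=O)[C@@H](I)C(C)(C)[C@]13C[C@@H]1[C@H]2[C@]1(C)[C@H]3OC(C)=O | intermediate (not isolated)
33 | CNP0197219.1, (1S,3S,4R,6S,8R,9R,10R,11R) in the atom labels used here: C12, C3 and C11 acetates, C4 alcohol | CC(=O)OC[C@]12C[C@H](OC(C)=O)[C@H](O)C(C)(C)[C@]13C[C@@H]1[C@H]2[C@]1(C)[C@H]3OC(C)=O | target

## Step count and least certain steps

Total: 20 steps. Longest linear sequence: 19 steps (steps 1–3 and 5–20); step 4 is a one-step branch.

**Step 14 (key step).** The most likely failure is heterolysis of the allylic C3–O bond in competition with the concerted shift, which would break the stereochemical relay from C3 to C6. The other failure is simply no reaction: two fully substituted termini must join while the alkenyl group and the C12 arm are syn-axial. Fallback by another mechanism, intramolecular Tsuji–Trost allylation: set out from 20, convert the C3 hydroxyl with methyl chloroformate and pyridine into the allylic methyl carbonate ketal F1, hydrolyse the ketal (PPTS, wet acetone) to the keto carbonate F2, and treat F2 with Pd(PPh3)4 in THF. The π-allyl complex can be closed by the ketone enolate only from C6 onto C5, because every other combination gives a four- or eight-membered ring, and the route is rejoined at 23. The C6 configuration would then rest on C1 alone, so the C6 epimer would have to be removed by chromatography.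

**Step 5.** Carbon–carbon bond formation between a tertiary carbanion and a secondary α-chloro ketone may be slow. Dehydrohalogenation, Favorskii-type consumption of 10 or O-alkylation could then take over, and the trans selectivity could erode. Fallback with the bonds formed in the opposite order: alkylate 4 first with 10 (NaH, THF; the classical malonate/α-chlorocyclopentanone reaction) to diallyl 2-(3-methyl-2-oxocyclopentyl)malonate F3, then with 3 to the diketo malonate F4. Reduce the enone carbonyl of F4 with the same oxazaborolidine/catecholborane system to the hydroxy diester F5 and lactonise under equilibrating conditions (K2CO3, THF), which should favour the lactone with the bulky cyclopentyl group trans to the alkenyl group and rejoins the route at 11. The price is a chemoselectivity demand in the reduction and thermodynamic, not kinetic, control of C1.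

**Step 16.** The base may mainly deprotonate the γ-position of the enone (unproductive dienolate), the Michael addition is reversible, and displacement of sulfinate in the strained bicyclic enolate may be slow. Fallback through a diazoalkane: set out from 24 (isolated from step 15). Deprotonate the sulfone with LiN(iPr)2 at −78 °C and oxidise the carbanion with Me3SiOOSiMe3 to the C9 aldehyde silyl enol ether F6. Oxidise F6 with Pd(OAc)2 to the enone aldehyde F7, then condense with tosylhydrazide to the tosylhydrazone F8. Warming F8 with NaH in toluene should give the diazoalkane, which adds across C8=C10 to the pyrazoline F9; loss of nitrogen on heating or irradiation closes the cyclopropane and rejoins the route at 27.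

**Step 19.** The delocalised cation may be captured at the cyclopropane carbons C8 or C9 (ring-opened homoallylic acetates), or the C3=C4 π bond may take part transannularly. Sulfonylation of the buried hydroxyl may also be incomplete. Fallback without a sulfonate and without a solvent-separated cation: set out from 29 and run a Mitsunobu inversion with acetic acid (PBu3, di-tert-butyl azodicarboxylate, toluene), in which acetate enters from the C7 flank as the activated oxygen leaves. This gives 31 directly and makes no new compound.

**Step 20.** Iodonium formation on the wrong face, opening at C4 instead of C3, or participation of the C12 acetate would give the wrong diol face or the wrong acetate position. Fallback by hydrogen-bond-directed osmylation: set out from 31 and remove the primary acetate selectively (K2CO3, MeOH, 0 °C) to the C12 alcohol F10. Dihydroxylate with OsO4·TMEDA in CH2Cl2 at −78 °C, where the axial CH2OH should direct the reagent to its own face, giving the triol F11 after cleavage of the osmate ester. Treat F11 with trimethyl orthoacetate and PPTS, then Ac2O and pyridine, to obtain the cyclic C3/C4 orthoester C12 acetate F12. Mild aqueous acetic acid should open F12 to the axial C3 acetate and equatorial C4 alcohol, which is 33.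

## Further compounds

F1 | step 14 | allylic methyl carbonate of 20 (ketal intact) | O=S(=O)(c1ccccc1)C[C@](COC(=O)C(C)(C)C)(C1CCC(C)C12OCCO2)C[C@H](C=C(C)C)OC(=O)OC
F2 | step 14 | keto carbonate (C11 ketone free, C3 methyl carbonate) | O=S(=O)(c1ccccc1)C[C@](COC(=O)C(C)(C)C)(C1CCC(C)C1=O)C[C@H](C=C(C)C)OC(=O)OC
F3 | step 5 | diallyl 2-(3-methyl-2-oxocyclopentyl)malonate | C=CCOC(=O)C(C1CCC(C)C1=O)C(=O)OCC=C
F4 | step 5 | diallyl 2-(3-methyl-2-oxocyclopentyl)-2-(4-methyl-2-oxopent-3-en-1-yl)malonate | C=CCOC(=O)C(CC(=O)C=C(C)C)(C1CCC(C)C1=O)C(=O)OCC=C
F5 | step 5 | diallyl 2-[(2R)-2-hydroxy-4-methylpent-3-en-1-yl]-2-(3-methyl-2-oxocyclopentyl)malonate | C=CCOC(=O)C(C[C@@H](O)C=C(C)C)(C1CCC(C)C1=O)C(=O)OCC=C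
F6 | step 16 | C9 aldehyde silyl enol ether (24 with CHO in place of CH2SO2Ph) | CC(C)(C)C(=O)OC[C@]1(C=O)CC=CC(C)(C)[C@]12CCC(C)=C2O[Si](C)(C)C
F7 | step 16 | C9 aldehyde enone | CC(C)(C)C(=O)OC[C@]1(C=O)CC=CC(C)(C)[C@]12CC=C(C)C2=O
F8 | step 16 | tosylhydrazone of F7 | CC(C)(C)C(=O)OC[C@]1(C=NNS(=O)(=O)c2ccc(C)cc2)CC=CC(C)(C)[C@]12CC=C(C)C2=O
F9 | step 16 | cage-fused 1-pyrazoline (C9–C8 formed, N=N bridging C9 and C10) | CC(C)(C)C(=O)OC[C@]12CC=CC(C)(C)[C@]13C[C@@H]4[C@H]2N=N[C@]4(C)C3=O
F0 | step 19 | none | none
F10 | step 20 | C12 alcohol C11 acetate (ring-A alkene) | OC[C@]12CC=CC(C)(C)[C@]13C[C@@H]1[C@H]2[C@]1(C)[C@H]3OC(C)=O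
F11 | step 20 | C12, C3, C4 triol C11 acetate | OC[C@]12C[C@H](O)[C@H](O)C(C)(C)[C@]13C[C@@H]1[C@H]2[C@]1(C)[C@H]3OC(C)=O
F12 | step 20 | cyclic C3/C4 methyl orthoacetate with C12 and C11 acetates | CC(=O)OC[C@]12C[C@@H]3OC(C)(OC)O[C@@H]3C(C)(C)[C@]14C[C@@H]1[C@H]2[C@]1(C)[C@H]4OC(C)=O
A1 | alternative 1 | cage-fused 2-ethoxytetrahydropyran with C12 pinacol boronate | CC1(C)OB(C[C@]23C[C@@H](OCC)O[C@@H]4[C@@]2(C(C)(C)C=C)C[C@@H]5[C@H]3[C@]45C)OC1(C)C
A2 | alternative 1 | cage bromoacetal with exocyclic alkenylboronate at C1 | CC1(C)OB(C=C2[C@]3(C(C)(C)C=C)C[C@@H]4[C@H]2[C@]4(C)[C@@H]3OC(CBr)OCC)OC1(C)C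
A3 | alternative 2 | ring A-fused 7,7-dimethoxynorbornene nitro ester | COC(=O)[C@]12C[C@@H]3OC(C)(C)O[C@@H]3C(C)(C)[C@]14C=C[C@@](C)(C4(OC)OC)[C@@H]2[N+](=O)[O-]
A4 | alternative 2 | 5,5-dimethoxycyclopentadiene with tethered nitroacrylate (alkene geometry as required) | COC(=O)C(=C[N+](=O)[O-])C[C@@H]1OC(C)(C)O[C@@H]1C(C)(C)C1=CC=C(C)C1(OC)OC
A5 | alternative 3 | tricyclic cyclobutane photoadduct | c1ccccc1COC[C@]12C[C@@H]3OC(C)(C)O[C@@H]3C(C)(C)[C@]14CCC(=O)[C@]4(O[Si](C)(C)C(C)(C)C)[C@@H]2O[Si](C)(C)C(C)(C)C
A6 | alternative 3 | 2-silyloxycyclopent-2-enone with tethered silyl enol ether | c1ccccc1COCC(=CO[Si](C)(C)C(C)(C)C)C[C@@H]1OC(C)(C)O[C@@H]1C(C)(C)C1=C(O[Si](C)(C)C(C)(C)C)C(=O)CC1
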